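**Assumption:** the target is the single stereoisomer written in the SMILES, i.e. (6S,7S,10S,11R,12S,14S,15R) with 2E and 8E alkenes, using geldanamycin-type numbering (C1 amide carbonyl, C15 benzylic carbinol, C16–C21 arene, OH on C18, N on C20). Compounds 1, 3, 14 and 18 are taken as purchasable; 1 is the L-glutamic-acid-derived lactone.

**Retrosynthetic overview**
1. The 19-membered lactam is closed last at the aryl C20–N bond by light-driven Ni-catalysed N-arylation of bromo-amide 29.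
2. C7–C8: alkenylzinc from alkyne 25 (hydrozirconation) adds to α-methoxy aldehyde 7 under chelation control, setting C7.
3. C15–aryl: aryl Grignard 20 adds to lactol 17 (Felkin, sets C15); C10–C11: (Z)-crotylboration of α-methoxy aldehyde 13 (sets C10 and C11).
4. Both α-methoxy aldehydes (C3–C7 and C11–C15) come from the same lactone 1, which supplies C6 and C12; C14 comes from cis-hydrogenation of its α-methylene derivative.
5. Ring order: temporary δ-lactone 16 (template, opened in step 13), then the macrolactam.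

**Route**

Step 1
Reactants: 1 (5S)-5-(trityloxymethyl)oxolan-2-one
Product: 2 methyl (4S)-4-methoxy-5-(trityloxy)pentanoate
Conditions: KOH (powdered), DMSO, rt, 15 min; then MeI, rt, 1 h
Reagents that add atoms: iodomethane (CI); potassium hydroxide ([K+].[OH-])
Why: Hydroxide opens the lactone (saponification) and MeI then alkylates both the alkoxide and the carboxylate (Williamson etherification and carboxylate alkylation); the C–O bond at the stereocentre (later C6) is never broken.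

Step 2
Reactants: 2 methyl (4S)-4-methoxy-5-(trityloxy)pentanoate; 3 methyl 2-(triphenylphosphoranylidene)propanoate
Product: 5 methyl (2E,6S)-6-methoxy-2-methyl-7-(trityloxy)hept-2-enoate, via aldehyde 4 (not isolated)
Conditions: i-Bu2AlH (1.05 equiv), CH2Cl2, −78 °C; then 3 (1.5 equiv), −78 °C → rt
Reagents that add atoms: none
Why: Partial ester reduction at −78 °C gives the aldehyde, which undergoes Wittig olefination with the stabilised α-methyl ylide to give the E-trisubstituted enoate (C2=C3).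

Step 3
Reactants: 5 methyl (2E,6S)-6-methoxy-2-methyl-7-(trityloxy)hept-2-enoate
Product: 6 methyl (2E,6S)-7-hydroxy-6-methoxy-2-methylhept-2-enoate
Conditions: TsOH·H2O (10 mol%), MeOH/CH2Cl2, 0 °C → rt
Reagents that add atoms: none
Why: Acid-catalysed SN1 solvolysis of the trityl ether frees the primary alcohol without touching the enoate or the methyl ether.

Step 4
Reactants: 6 methyl (2E,6S)-7-hydroxy-6-methoxy-2-methylhept-2-enoate
Product: 7 methyl (2E,6S)-6-methoxy-2-methyl-7-oxohept-2-enoate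
Conditions: Dess–Martin periodinane, CH2Cl2, 0 °C → rt; used at once
Reagents that add atoms: none
Why: Dess–Martin oxidation gives the α-methoxy aldehyde under non-basic conditions that do not epimerise C6.

Step 5
Reactants: 1 (5S)-5-(trityloxymethyl)oxolan-2-one
Product: 9 (5S)-3-methylidene-5-(trityloxymethyl)oxolan-2-one, via sodium hydroxymethylene-lactone enolate 8 (not isolated)
Conditions: NaH, HCO2Et, THF, 0 °C → rt; then paraformaldehyde, THF, 65 °C
Reagents that add atoms: paraformaldehyde (C=O)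
Why: Claisen formylation followed by aldol reaction with formaldehyde and loss of formate (Murray α-methylenation of lactones) installs the carbon that becomes the C14 methyl.

Step 6
Reactants: 9 (5S)-3-methylidene-5-(trityloxymethyl)oxolan-2-one
Product: 10 (3S,5S)-3-methyl-5-(trityloxymethyl)oxolan-2-one
Conditions: H2 (1 atm), 10% Pd/C, EtOAc, rt
Reagents that add atoms: none
Why: Heterogeneous hydrogenation adds hydrogen anti to the trityloxymethyl group, so the new methyl ends cis to it (3S, later C14; substrate control, about 9:1 expected, minor trans isomer removed by chromatography).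

Step 7
Reactants: 10 (3S,5S)-3-methyl-5-(trityloxymethyl)oxolan-2-one
Product: 11 methyl (2S,4S)-4-methoxy-2-methyl-5-(trityloxy)pentanoate
Conditions: KOH (powdered), DMSO, rt, 10 min; then MeI, 0 °C → rt, 30 min
Reagents that add atoms: iodomethane (CI); potassium hydroxide ([K+].[OH-])
Why: Same saponification and double O-methylation as step 1; hydroxide attacks the lactone carbonyl far faster than it enolises it and the carboxylate is not enolisable, so C14 is kept while C12 gains its methyl ether.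

Step 8
Reactants: 11 methyl (2S,4S)-4-methoxy-2-methyl-5-(trityloxy)pentanoate
Product: 12 methyl (2S,4S)-5-hydroxy-4-methoxy-2-methylpentanoate
Conditions: TsOH·H2O (10 mol%), MeOH, 0 °C → rt; Et3N quench
Reagents that add atoms: none
Why: Acid-catalysed SN1 solvolysis of the trityl ether; methanol as solvent keeps the δ-hydroxy ester open.

Step 9
Reactants: 12 methyl (2S,4S)-5-hydroxy-4-methoxy-2-methylpentanoate
Product: 13 methyl (2S,4S)-4-methoxy-2-methyl-5-oxopentanoate
Conditions: Dess–Martin periodinane, CH2Cl2, 0 °C → rt; used at once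
Reagents that add atoms: none
Why: Dess–Martin oxidation gives the α-methoxy aldehyde (C11) without epimerising C12 or C14.

Step 10
Reactants: 13 methyl (2S,4S)-4-methoxy-2-methyl-5-oxopentanoate; 14 2-[(2Z)-but-2-en-1-yl]-4,4,5,5-tetramethyl-1,3,2-dioxaborolane
Product: 16 (3S,5S,6R)-6-[(2S)-but-3-en-2-yl]-5-methoxy-3-methyloxan-2-one, via hydroxy ester 15 (not isolated)
Conditions: 14 (1.5 equiv), PhMe, 4 Å MS, rt, 48 h; aq. NaHCO3 work-up; then TsOH·H2O (5 mol%), PhMe, rt
Reagents that add atoms: none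
Why: Crotylboration through a closed six-membered Zimmerman–Traxler transition state: the Z reagent gives the 10,11-syn relation and the α-methoxy stereocentre directs Felkin/Cornforth attack to the 11,12-anti isomer (10S,11R), after which acid-catalysed lactonisation ties C11–OH and C15 into the δ-lactone.

Step 11
Reactants: 16 (3S,5S,6R)-6-[(2S)-but-3-en-2-yl]-5-methoxy-3-methyloxan-2-one
Product: 17 (3S,5S,6R)-6-[(2S)-but-3-en-2-yl]-5-methoxy-3-methyloxan-2-ol (anomer mixture)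
Conditions: i-Bu2AlH (1.1 equiv), CH2Cl2, −78 °C; aq. KNaC4H4O6 (potassium sodium tartrate) work-up
Reagents that add atoms: none
Why: Half-reduction of the δ-lactone (stable aluminium lactolate at −78 °C) gives the lactol, a masked C15 aldehyde with C11–OH protected internally.

Step 12
Reactants: 18 3,5-dibromophenol
Product: 19 (3,5-dibromophenoxy)tri(propan-2-yl)silane
Conditions: TIPSCl, imidazole, DMF, rt
Reagents that add atoms: chlorotri(propan-2-yl)silane (CC(C)[Si](Cl)(C(C)C)C(C)C)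
Why: Standard silylation of the phenol; the TIPS ether survives the later organometallic and basic steps.

Step 13
Reactants: 17 (3S,5S,6R)-6-[(2S)-but-3-en-2-yl]-5-methoxy-3-methyloxan-2-ol; 19 (3,5-dibromophenoxy)tri(propan-2-yl)silane
Product: 21 (1R,2S,4S,5R,6S)-1-[3-bromo-5-(triisopropylsilyloxy)phenyl]-4-methoxy-2,6-dimethyloct-7-ene-1,5-diol, via aryl Grignard 20 (not isolated)
Conditions: 19 (2.6 equiv), i-PrMgCl·LiCl (2.5 equiv), THF, −15 °C; then 17, −40 → 0 °C; aq. NH4Cl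
Reagents that add atoms: none
Why: Mono bromine–magnesium exchange gives the aryl Grignard, which adds to the open aldehyde form of the lactol under Felkin–Anh control from the C14 methyl stereocentre to give the 14,15-syn (15R) benzylic alcohol (about 4:1 expected; epimer separated).

Step 14
Reactants: 21 (1R,2S,4S,5R,6S)-1-[3-bromo-5-(triisopropylsilyloxy)phenyl]-4-methoxy-2,6-dimethyloct-7-ene-1,5-diol
Product: 22 {3-bromo-5-[(1R,2S,4S,5R,6S)-1,5-bis(tert-butyldimethylsilyloxy)-4-methoxy-2,6-dimethyloct-7-en-1-yl]phenoxy}tri(propan-2-yl)silane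
Conditions: TBSOTf (3 equiv), 2,6-lutidine, CH2Cl2, −78 → 0 °C
Reagents that add atoms: tert-butyldimethylsilyl trifluoromethanesulfonate (CC(C)(C)[Si](C)(C)OS(=O)(=O)C(F)(F)F)
Why: Silyl triflate silylation protects both hindered secondary alcohols (C11, C15) in one operation.

Step 15
Reactants: 22 {3-bromo-5-[(1R,2S,4S,5R,6S)-1,5-bis(tert-butyldimethylsilyloxy)-4-methoxy-2,6-dimethyloct-7-en-1-yl]phenoxy}tri(propan-2-yl)silane
Product: 23 (2R,3R,4S,6S,7R)-7-[3-bromo-5-(triisopropylsilyloxy)phenyl]-3,7-bis(tert-butyldimethylsilyloxy)-4-methoxy-2,6-dimethylheptanal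
Conditions: O3, CH2Cl2, −78 °C (Sudan Red 7B end point); then PPh3, −78 °C → rt
Reagents that add atoms: ozone ([O-][O+]=O)
Why: Ozonolysis with reductive work-up cleaves the terminal alkene to the C9 aldehyde; the indicator stops ozone before it attacks the bromoarene (the C10 descriptor changes to R only through CIP priorities).

Step 16
Reactants: 23 (2R,3R,4S,6S,7R)-7-[3-bromo-5-(triisopropylsilyloxy)phenyl]-3,7-bis(tert-butyldimethylsilyloxy)-4-methoxy-2,6-dimethylheptanal
Product: 25 {3-bromo-5-[(1R,2S,4S,5R,6S)-1,5-bis(tert-butyldimethylsilyloxy)-4-methoxy-2,6-dimethylnon-7-yn-1-yl]phenoxy}tri(propan-2-yl)silane, via terminal alkyne 24 (not isolated)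
Conditions: TMSCHN2, n-BuLi, THF, −78 °C; 23, −78 → 0 °C; then LiN(SiMe3)2, MeI, −78 °C → rt
Reagents that add atoms: (trimethylsilyl)diazomethane (C[Si](C)(C)C=[N+]=[N-]); iodomethane (CI)
Why: Colvin homologation (alkylidene carbene 1,2-hydrogen shift) gives the terminal alkyne, whose acetylide is methylated in the same flask; LiN(SiMe3)2 does not exchange the aryl bromide.

Step 17
Reactants: 25 {3-bromo-5-[(1R,2S,4S,5R,6S)-1,5-bis(tert-butyldimethylsilyloxy)-4-methoxy-2,6-dimethylnon-7-yn-1-yl]phenoxy}tri(propan-2-yl)silane; 7 methyl (2E,6S)-6-methoxy-2-methyl-7-oxohept-2-enoate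
Product: 28 methyl (2E,6S,7S,8E,10S,11R,12S,14S,15R)-15-[3-bromo-5-(triisopropylsilyloxy)phenyl]-11,15-bis(tert-butyldimethylsilyloxy)-7-hydroxy-6,12-dimethoxy-2,8,10,14-tetramethylpentadeca-2,8-dienoate, via alkenylzirconocene 26 (not isolated), via alkenylzinc 27 (not isolated)
Conditions: Cp2Zr(H)Cl (1.3 equiv), THF, 50 °C; Me2Zn (1.3 equiv), −78 °C; then 7 (1.5 equiv), −78 → 0 °C; aq. NH4Cl
Reagents that add atoms: none
Why: Syn hydrozirconation places zirconium on the less hindered methyl-bearing alkyne carbon, zirconium-to-zinc transmetalation (Wipf protocol) gives the E-alkenylzinc, and its addition to the α-methoxy aldehyde through the five-membered Cram chelate sets 7S (6,7-syn).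

Step 18
Reactants: 28 methyl (2E,6S,7S,8E,10S,11R,12S,14S,15R)-15-[3-bromo-5-(triisopropylsilyloxy)phenyl]-11,15-bis(tert-butyldimethylsilyloxy)-7-hydroxy-6,12-dimethoxy-2,8,10,14-tetramethylpentadeca-2,8-dienoate
Product: 29 (2E,6S,7S,8E,10S,11R,12S,14S,15R)-15-[3-bromo-5-(triisopropylsilyloxy)phenyl]-11,15-bis(tert-butyldimethylsilyloxy)-7-hydroxy-6,12-dimethoxy-2,8,10,14-tetramethylpentadeca-2,8-dienamide
Conditions: AlMe3, NH4Cl, PhMe, 0 °C → rt; then 28, 50 °C; aq. KNaC4H4O6 work-up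
Reagents that add atoms: ammonium chloride ([NH4+].[Cl-])
Why: Weinreb aminolysis with the aluminium amide formed from AlMe3 and NH4Cl converts the methyl ester directly into the primary amide without disturbing the silyl ethers or the aryl bromide.

Step 19
Reactants: 29 (2E,6S,7S,8E,10S,11R,12S,14S,15R)-15-[3-bromo-5-(triisopropylsilyloxy)phenyl]-11,15-bis(tert-butyldimethylsilyloxy)-7-hydroxy-6,12-dimethoxy-2,8,10,14-tetramethylpentadeca-2,8-dienamide
Product: 30 11,15-bis-O-(tert-butyldimethylsilyl)-18-O-(triisopropylsilyl) derivative of the target macrolactam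
Conditions: NiBr2·DME (15 mol%), 4,4′-di-tert-butyl-2,2′-bipyridine (15 mol%), [Ir(ppy)2(dtbbpy)]PF6 (2 mol%), K3PO4 (3 equiv), MeCN/DMA 9:1, 2 mM, 450 nm LEDs, 30 °C
Reagents that add atoms: none
Why: Proposed new method: light-driven nickel-catalysed intramolecular N-arylation of a primary enamide (macro-Goldberg-type amidation) — the aryl bromide adds oxidatively to low-valent nickel, the K3PO4-deprotonated amide binds the arylnickel bromide, and oxidation (or triplet sensitisation) of the divalent aryl(amido)nickel species by the excited iridium photocatalyst triggers C–N reductive elimination from trivalent nickel at 30 °C, closing the 19-membered lactam under high dilution; the closest known reactions are the intermolecular nickel/photoredox N-arylation of amides, carbamates and sulfonamides with aryl bromides and the thermal CuI/diamine macrolactam closure of related ansamycins.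

Step 20
Reactants: 30 11,15-bis-O-(tert-butyldimethylsilyl)-18-O-(triisopropylsilyl) derivative of the target macrolactam
Product: 31 target macrolactam CNP0366451.1
Conditions: TBAF/AcOH (1:1, 8 equiv), THF, rt → 40 °C
Reagents that add atoms: none
Why: Fluoride-mediated desilylation removes the two TBS ethers and the aryl TIPS ether in one operation without touching any stereocentre.

**Compound list**

1 | (5S)-5-(trityloxymethyl)oxolan-2-one | O=C1CC[C@@H](COC(c2ccccc2)(c2ccccc2)c2ccccc2)O1 | starting material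
2 | methyl (4S)-4-methoxy-5-(trityloxy)pentanoate | COC(=O)CC[C@H](OC)COC(c1ccccc1)(c1ccccc1)c1ccccc1 | intermediate
3 | methyl 2-(triphenylphosphoranylidene)propanoate | COC(=O)C(C)=P(c1ccccc1)(c1ccccc1)c1ccccc1 | starting material
4 | (4S)-4-methoxy-5-(trityloxy)pentanal | O=CCC[C@H](OC)COC(c1ccccc1)(c1ccccc1)c1ccccc1 | intermediate
5 | methyl (2E,6S)-6-methoxy-2-methyl-7-(trityloxy)hept-2-enoate | COC(=O)/C(C)=C/CC[C@H](OC)COC(c1ccccc1)(c1ccccc1)c1ccccc1 | intermediate
6 | methyl (2E,6S)-7-hydroxy-6-methoxy-2-methylhept-2-enoate | COC(=O)/C(C)=C/CC[C@H](OC)CO | intermediate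
7 | methyl (2E,6S)-6-methoxy-2-methyl-7-oxohept-2-enoate | COC(=O)/C(C)=C/CC[C@H](OC)C=O | intermediate
8 | sodium [(5S)-2-oxo-5-(trityloxymethyl)oxolan-3-ylidene]methanolate | [Na+].[O-]C=C1C[C@@H](COC(c2ccccc2)(c2ccccc2)c2ccccc2)OC1=O | intermediate
9 | (5S)-3-methylidene-5-(trityloxymethyl)oxolan-2-one | C=C1C[C@@H](COC(c2ccccc2)(c2ccccc2)c2ccccc2)OC1=O | intermediate
10 | (3S,5S)-3-methyl-5-(trityloxymethyl)oxolan-2-one (cis) | C[C@H]1C[C@@H](COC(c2ccccc2)(c2ccccc2)c2ccccc2)OC1=O | intermediate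
11 | methyl (2S,4S)-4-methoxy-2-methyl-5-(trityloxy)pentanoate | COC(=O)[C@@H](C)C[C@H](OC)COC(c1ccccc1)(c1ccccc1)c1ccccc1 | intermediate
12 | methyl (2S,4S)-5-hydroxy-4-methoxy-2-methylpentanoate | COC(=O)[C@@H](C)C[C@H](OC)CO | intermediate
13 | methyl (2S,4S)-4-methoxy-2-methyl-5-oxopentanoate | COC(=O)[C@@H](C)C[C@H](OC)C=O | intermediate
14 | 2-[(2Z)-but-2-en-1-yl]-4,4,5,5-tetramethyl-1,3,2-dioxaborolane | C/C=C\CB1OC(C)(C)C(C)(C)O1 | starting material
15 | methyl (2S,4S,5R,6S)-5-hydroxy-4-methoxy-2,6-dimethyloct-7-enoate | C=C[C@H](C)[C@@H](O)[C@@H](OC)C[C@H](C)C(=O)OC | intermediate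
16 | (3S,5S,6R)-6-[(2S)-but-3-en-2-yl]-5-methoxy-3-methyloxan-2-one | C=C[C@H](C)[C@H]1OC(=O)[C@@H](C)C[C@@H]1OC | intermediate
17 | (3S,5S,6R)-6-[(2S)-but-3-en-2-yl]-5-methoxy-3-methyloxan-2-ol (anomer mixture) | C=C[C@H](C)[C@H]1OC(O)[C@@H](C)C[C@@H]1OC | intermediate
18 | 3,5-dibromophenol | Oc1cc(Br)cc(Br)c1 | starting material
19 | (3,5-dibromophenoxy)tri(propan-2-yl)silane | CC(C)[Si](Oc1cc(Br)cc(Br)c1)(C(C)C)C(C)C | intermediate
20 | [3-bromo-5-(triisopropylsilyloxy)phenyl]magnesium chloride (LiCl complex) | CC(C)[Si](Oc1cc(Br)cc([Mg]Cl)c1)(C(C)C)C(C)C | intermediate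
21 | (1R,2S,4S,5R,6S)-1-[3-bromo-5-(triisopropylsilyloxy)phenyl]-4-methoxy-2,6-dimethyloct-7-ene-1,5-diol | C=C[C@H](C)[C@@H](O)[C@@H](OC)C[C@H](C)[C@@H](O)c1cc(Br)cc(O[Si](C(C)C)(C(C)C)C(C)C)c1 | intermediate
22 | {3-bromo-5-[(1R,2S,4S,5R,6S)-1,5-bis(tert-butyldimethylsilyloxy)-4-methoxy-2,6-dimethyloct-7-en-1-yl]phenoxy}tri(propan-2-yl)silane | C=C[C@H](C)[C@@H](O[Si](C)(C)C(C)(C)C)[C@@H](OC)C[C@H](C)[C@@H](O[Si](C)(C)C(C)(C)C)c1cc(Br)cc(O[Si](C(C)C)(C(C)C)C(C)C)c1 | intermediate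
23 | (2R,3R,4S,6S,7R)-7-[3-bromo-5-(triisopropylsilyloxy)phenyl]-3,7-bis(tert-butyldimethylsilyloxy)-4-methoxy-2,6-dimethylheptanal | O=C[C@H](C)[C@@H](O[Si](C)(C)C(C)(C)C)[C@@H](OC)C[C@H](C)[C@@H](O[Si](C)(C)C(C)(C)C)c1cc(Br)cc(O[Si](C(C)C)(C(C)C)C(C)C)c1 | intermediate
24 | {3-bromo-5-[(1R,2S,4S,5R,6S)-1,5-bis(tert-butyldimethylsilyloxy)-4-methoxy-2,6-dimethyloct-7-yn-1-yl]phenoxy}tri(propan-2-yl)silane | C#C[C@H](C)[C@@H](O[Si](C)(C)C(C)(C)C)[C@@H](OC)C[C@H](C)[C@@H](O[Si](C)(C)C(C)(C)C)c1cc(Br)cc(O[Si](C(C)C)(C(C)C)C(C)C)c1 | intermediate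
25 | {3-bromo-5-[(1R,2S,4S,5R,6S)-1,5-bis(tert-butyldimethylsilyloxy)-4-methoxy-2,6-dimethylnon-7-yn-1-yl]phenoxy}tri(propan-2-yl)silane | CC#C[C@H](C)[C@@H](O[Si](C)(C)C(C)(C)C)[C@@H](OC)C[C@H](C)[C@@H](O[Si](C)(C)C(C)(C)C)c1cc(Br)cc(O[Si](C(C)C)(C(C)C)C(C)C)c1 | intermediate
26 | chlorobis(η5-cyclopentadienyl)[(E)-alkenyl]zirconium from 25, Zr on C8 (cyclopentadienyl rings drawn σ-bonded) | Cl[Zr](C1C=CC=C1)(C1C=CC=C1)/C(C)=C/[C@H](C)[C@@H](O[Si](C)(C)C(C)(C)C)[C@@H](OC)C[C@H](C)[C@@H](O[Si](C)(C)C(C)(C)C)c1cc(Br)cc(O[Si](C(C)C)(C(C)C)C(C)C)c1 | intermediate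
27 | methyl[(E)-alkenyl]zinc from 26, Zn on C8 | C[Zn]/C(C)=C/[C@H](C)[C@@H](O[Si](C)(C)C(C)(C)C)[C@@H](OC)C[C@H](C)[C@@H](O[Si](C)(C)C(C)(C)C)c1cc(Br)cc(O[Si](C(C)C)(C(C)C)C(C)C)c1 | intermediate
28 | methyl (2E,6S,7S,8E,10S,11R,12S,14S,15R)-15-[3-bromo-5-(triisopropylsilyloxy)phenyl]-11,15-bis(tert-butyldimethylsilyloxy)-7-hydroxy-6,12-dimethoxy-2,8,10,14-tetramethylpentadeca-2,8-dienoate | COC(=O)/C(C)=C/CC[C@H](OC)[C@@H](O)/C(C)=C/[C@H](C)[C@@H](O[Si](C)(C)C(C)(C)C)[C@@H](OC)C[C@H](C)[C@@H](O[Si](C)(C)C(C)(C)C)c1cc(Br)cc(O[Si](C(C)C)(C(C)C)C(C)C)c1 | intermediate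
29 | (2E,6S,7S,8E,10S,11R,12S,14S,15R)-15-[3-bromo-5-(triisopropylsilyloxy)phenyl]-11,15-bis(tert-butyldimethylsilyloxy)-7-hydroxy-6,12-dimethoxy-2,8,10,14-tetramethylpentadeca-2,8-dienamide | NC(=O)/C(C)=C/CC[C@H](OC)[C@@H](O)/C(C)=C/[C@H](C)[C@@H](O[Si](C)(C)C(C)(C)C)[C@@H](OC)C[C@H](C)[C@@H](O[Si](C)(C)C(C)(C)C)c1cc(Br)cc(O[Si](C(C)C)(C(C)C)C(C)C)c1 | intermediate
30 | 11,15-bis-O-(tert-butyldimethylsilyl)-18-O-(triisopropylsilyl) derivative of the target macrolactam (2E,8E; 6S,7S,10S,11R,12S,14S,15R) | CO[C@H]1C[C@H](C)[C@@H](O[Si](C)(C)C(C)(C)C)c2cc(O[Si](C(C)C)(C(C)C)C(C)C)cc(c2)NC(=O)/C(C)=C/CC[C@H](OC)[C@@H](O)/C(C)=C/[C@H](C)[C@H]1O[Si](C)(C)C(C)(C)C | intermediate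
31 | CNP0366451.1: 19-membered ansa-lactam, (2E,8E; 6S,7S,10S,11R,12S,14S,15R)-7,11,15,18-tetrahydroxy-6,12-dimethoxy-2,8,10,14-tetramethyl (C1 amide carbonyl bonded to N on C20 of the arene, C15 bonded to C16) | CO[C@H]1C[C@H](C)[C@@H](O)c2cc(O)cc(c2)NC(=O)/C(C)=C/CC[C@H](OC)[C@@H](O)/C(C)=C/[C@H](C)[C@H]1O | target

**Step count**

Total steps: 20. Longest linear sequence: 15 (steps 5–11 and 13–20, from 1 to 31).

**Three steps most likely to fail**

Step 13 (aryl Grignard addition to lactol 17). Felkin control from an α-methyl stereocentre whose other substituent is only a CH2 chain may give a modest ratio at C15. The fallback sets out from lactone 16 and reaches C15 by reduction and inversion instead of addition. AlMe3/MeNHOMe·HCl opens 16 to the hydroxy Weinreb amide F1, and TBSOTf/2,6-lutidine gives the silyl ether F2. Aryl Grignard 20 converts this into the aryl ketone F3. LiBH(s-Bu)3 at −78 °C reduces the ketone with high Felkin selectivity to the 14,15-anti (15S) alcohol F4. Mitsunobu inversion (4-nitrobenzoic acid, PPh3, DIAD) gives the 15R 4-nitrobenzoate F5, and K2CO3/MeOH at 0 °C gives the 15R alcohol F6. TBSOTf/2,6-lutidine then gives 22, where the route resumes at step 15.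

Step 17 (hydrozirconation, zinc transmetalation, aldehyde addition). The risks are the regioselectivity of hydrozirconation on the hindered internal alkyne, reduction of aldehyde 7 by residual Cp2Zr(H)Cl, and an insufficient chelate ratio at C7. The fallback sets out from alkyne 25. Hydrozirconation followed by I2 gives the isolable E-alkenyl iodide F7. Iodine–magnesium exchange with i-PrMgCl·LiCl at −20 °C, which is faster than exchange of the electron-rich aryl bromide, gives the alkenylmagnesium chloride F8. This is added at −78 °C to aldehyde 7 precomplexed with MgBr2·OEt2 in CH2Cl2 (Cram-chelate Grignard addition) and gives 28, where the route resumes at step 18.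

Step 19 (proposed light-driven nickel macro-N-arylation). The risks are oligomerisation, protodebromination and competing O-arylation by the free C7–OH. The fallback uses known chemistry and moves the ring closure to the acyl C–N bond; it sets out from ester 28. Pd2(dba)3/Xantphos-catalysed amination with benzophenone imine (Cs2CO3, dioxane, 90 °C) gives the N-diphenylmethylidene aniline F9. NH2OH·HCl/NaOAc in MeOH releases the aniline ester F10. Me3SnOH in 1,2-dichloroethane at 80 °C gives the seco amino acid F11. Macrolactamisation with BOP-Cl/i-Pr2NEt in toluene at 85 °C under high dilution, the classical ansamycin ring closure, gives 30, where the route resumes at step 20.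

**Further compounds**

F1 | step 13 | (2S,4S,5R,6S)-5-hydroxy-N,4-dimethoxy-N,2,6-trimethyloct-7-enamide | C=C[C@H](C)[C@@H](O)[C@@H](OC)C[C@H](C)C(=O)N(C)OC
F2 | step 13 | (2S,4S,5R,6S)-5-(tert-butyldimethylsilyloxy)-N,4-dimethoxy-N,2,6-trimethyloct-7-enamide | C=C[C@H](C)[C@@H](O[Si](C)(C)C(C)(C)C)[C@@H](OC)C[C@H](C)C(=O)N(C)OC
F3 | step 13 | (2S,4S,5R,6S)-1-[3-bromo-5-(triisopropylsilyloxy)phenyl]-5-(tert-butyldimethylsilyloxy)-4-methoxy-2,6-dimethyloct-7-en-1-one | C=C[C@H](C)[C@@H](O[Si](C)(C)C(C)(C)C)[C@@H](OC)C[C@H](C)C(=O)c1cc(Br)cc(O[Si](C(C)C)(C(C)C)C(C)C)c1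
F4 | step 13 | (1S,2S,4S,5R,6S)-1-[3-bromo-5-(triisopropylsilyloxy)phenyl]-5-(tert-butyldimethylsilyloxy)-4-methoxy-2,6-dimethyloct-7-en-1-ol | C=C[C@H](C)[C@@H](O[Si](C)(C)C(C)(C)C)[C@@H](OC)C[C@H](C)[C@H](O)c1cc(Br)cc(O[Si](C(C)C)(C(C)C)C(C)C)c1
F5 | step 13 | (1R,2S,4S,5R,6S)-1-[3-bromo-5-(triisopropylsilyloxy)phenyl]-5-(tert-butyldimethylsilyloxy)-4-methoxy-2,6-dimethyloct-7-en-1-yl 4-nitrobenzoate | C=C[C@H](C)[C@@H](O[Si](C)(C)C(C)(C)C)[C@@H](OC)C[C@H](C)[C@@H](OC(=O)c1ccc(cc1)[N+](=O)[O-])c2cc(Br)cc(O[Si](C(C)C)(C(C)C)C(C)C)c2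
F6 | step 13 | (1R,2S,4S,5R,6S)-1-[3-bromo-5-(triisopropylsilyloxy)phenyl]-5-(tert-butyldimethylsilyloxy)-4-methoxy-2,6-dimethyloct-7-en-1-ol | C=C[C@H](C)[C@@H](O[Si](C)(C)C(C)(C)C)[C@@H](OC)C[C@H](C)[C@@H](O)c1cc(Br)cc(O[Si](C(C)C)(C(C)C)C(C)C)c1
F7 | step 17 | {3-bromo-5-[(1R,2S,4S,5R,6S,7E)-1,5-bis(tert-butyldimethylsilyloxy)-8-iodo-4-methoxy-2,6-dimethylnon-7-en-1-yl]phenoxy}tri(propan-2-yl)silane | I/C(C)=C/[C@H](C)[C@@H](O[Si](C)(C)C(C)(C)C)[C@@H](OC)C[C@H](C)[C@@H](O[Si](C)(C)C(C)(C)C)c1cc(Br)cc(O[Si](C(C)C)(C(C)C)C(C)C)c1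
F8 | step 17 | (E)-alkenylmagnesium chloride from F7, Mg on C8 | Cl[Mg]/C(C)=C/[C@H](C)[C@@H](O[Si](C)(C)C(C)(C)C)[C@@H](OC)C[C@H](C)[C@@H](O[Si](C)(C)C(C)(C)C)c1cc(Br)cc(O[Si](C(C)C)(C(C)C)C(C)C)c1
F9 | step 19 | methyl ester 28 with the aryl bromide replaced by N=CPh2 (N-diphenylmethylidene aniline) | COC(=O)/C(C)=C/CC[C@H](OC)[C@@H](O)/C(C)=C/[C@H](C)[C@@H](O[Si](C)(C)C(C)(C)C)[C@@H](OC)C[C@H](C)[C@@H](O[Si](C)(C)C(C)(C)C)c1cc(N=C(c2ccccc2)c2ccccc2)cc(O[Si](C(C)C)(C(C)C)C(C)C)c1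
F10 | step 19 | methyl ester 28 with the aryl bromide replaced by NH2 (aniline ester) | COC(=O)/C(C)=C/CC[C@H](OC)[C@@H](O)/C(C)=C/[C@H](C)[C@@H](O[Si](C)(C)C(C)(C)C)[C@@H](OC)C[C@H](C)[C@@H](O[Si](C)(C)C(C)(C)C)c1cc(N)cc(O[Si](C(C)C)(C(C)C)C(C)C)c1
F11 | step 19 | seco amino acid (free carboxylic acid of F10) | OC(=O)/C(C)=C/CC[C@H](OC)[C@@H](O)/C(C)=C/[C@H](C)[C@@H](O[Si](C)(C)C(C)(C)C)[C@@H](OC)C[C@H](C)[C@@H](O[Si](C)(C)C(C)(C)C)c1cc(N)cc(O[Si](C(C)C)(C(C)C)C(C)C)c1
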